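The data are calculated with constants of no real substance, noise included.

Amounts first: in west and in alpha the charges of starting material, partner and rival reagent are the same, but alpha holds twice the protic impurity and runs to 4.0 min. Counted as fractions of the starting material charged, I wrote target as the whole minus two corrections, side product and leftover starting material, and reckoned those corrections.

the same everywhere: starting material 0.80 M
- west: partner 0.84 M; rival reagent 0.48 M; protic impurity 0.20 M; temperature 25 °C; run made earlier
- alpha: partner 0.840 M; rival reagent 0.480 M; protic impurity 0.400 M; temperature 25 °C; time 4.0 min
- epsilon: partner 0.840 M; rival reagent 0.480 M; protic impurity 0.400 M; temperature 40 °C; time 4.0 min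
- gamma: partner 0.840 M; rival reagent 0.480 M; protic impurity 0.400 M; temperature 55 °C; time 4.0 min

west run (percent of the starting material charged)

| time / s | target / % | side product / % | starting material / % |
|---|---|---|---|
| 10.0 | 19.6 | 35.3 | 44.4 |
| 12.0 | 21.9 | 37.6 | 40.3 |
| 20.0 | 28.4 | 40.9 | 29.9 |
| 30.0 | 33.2 | 42.5 | 22.3 |
| 50.0 | 41.8 | 43.8 | 13.6 |

(each reading ± 0.5 percentage points)

- the earlier runs were read with a standard deviation of 0.5 percentage points
- the earlier runs do not show what temperature does; that part of a forecast is a guess
- no earlier run changes the charge of protic impurity; that part of a forecast is a guess

* which of these there is most of at the end, counted by the starting material in it, alpha (starting material / side product / target)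
* which of these there is most of at the end, counted by the starting material in it, epsilon (starting material / side product / target)
* which of these there is most of at the end, counted by the starting material in it, gamma (starting material / side product / target)
* the largest of these amounts at the end, in percent of the starting material charged, alpha
* the largest of these amounts at the end, in percent of the starting material charged, epsilon
* the largest of these amounts at the end, in percent of the starting material charged, gamma

The rival reagent charge is 60.0% of the starting material charge. West's side product read 43.8% at its last reading, having risen 1.3 percentage points in the last step, so I took that as its end. I booked the gap of 16.2% as rival reagent lost to protic impurity. That gave a split of 2.70 between the two fates.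

I assumed that the ratio of starting material to impurity stayed near its charged value, 4.00 in west. My carried quantity is the capture weight, a selectivity factor: the split divided by that charged ratio, read from west as 0.676.

Alpha's charged ratio is half of west's, so I put its split at 1.35 and its side product at 34.5%, less than west's last reading.

For the leftover, west's starting material fell at 0.0247 /s late on. I scaled this by the partner left in alpha against west's, and ran it from west's 13.6% to the end of alpha. That reckoning left 0.871%, so I committed to target at 64.6% in alpha. For epsilon and gamma I guessed that the weight holds and dropped the leftover, giving 65.5% of target.

The forecast named target, target and target at 56%, 60% and 62%, saying “Warmer runs finish conversion”.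

The flasks gave target as the largest amount in alpha, target in epsilon and target in gamma, at 62.4%, 62.6% and 54.6%.

    rival reagent + protic impurity → quenched reagent (k = 0.255 /M/s, Ea = 50.0 kJ/mol)
    starting material + rival reagent → side product (k = 0.220 /M/s, Ea = 47.0 kJ/mol)
    starting material + partner → target (k = 0.0394 /M/s, Ea = 44.0 kJ/mol)
    target → over-reaction product (k = 1.34 × 10⁻⁵ /s, Ea = 108 kJ/mol)
    (constants at 25 °C)

Alpha's side product stood at 36.3% against my 34.5%, and gamma's at 35.5%. But gamma also held 9.88% as over-reaction product, a species absent from my balance. The neighbour flask is gamma with rival reagent cut to 0.19 M, or 0.238 equiv of the starting material. The same weight, at the same charged ratio, gave me 13.7% of side product for that flask. That flask ended with side product at 13.9%, over-reaction product at 13.0% and target at 73.1%.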